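The ten-membered carbocycle (ring A, C1–C10 in germacrane numbering) is disconnected at the C3–C4 σ-bond. Both epoxides are traced back to the E-olefins C1=C10 and C4=C5, so C4 becomes the iodine-bearing carbon of a vinyl iodide and C3 the terminus of a 1,3-diene. In one operation, 9-BBN hydroboration of the diene and intramolecular B-alkyl Suzuki–Miyaura coupling close ring A at C3–C4 and deliver the E-configured C4=C5 bond. The precursor is a fully substituted butenolide (ring B) whose neighbouring ring carbons C6 and C7 carry the iodopropenyl and dienyl chains, so the planar ring holds C3 and C4 within reach. Desilylation, two acylations and substrate-controlled double epoxidation complete the route.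

Key step: step 12

Remark: locants follow germacrane numbering (ring A = C1–C10; C11 = lactone α-carbon; C12 = lactone carbonyl; C13 = oxymethyl carbon; C14, C15 = methyls on C10, C4); TBS = tert-butyldimethylsilyl; methyl (S)-glycidate, methyl 3-hydroxypropanoate and ethyl but-2-ynoate are taken as commercial.

Step 1
Reactants: 1 methyl (2S)-oxirane-2-carboxylate
Product: 2 methyl (2S)-2-hydroxypent-4-ynoate
Conditions: HC≡CH, n-BuLi, THF, −78 °C; BF3·OEt2; then 1, −78 °C
Reagents that add atoms: acetylene (C#C)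
Why: Lewis-acid-promoted alkynylation of an epoxide: lithium acetylide/BF3 should open the unsubstituted epoxide carbon faster than it attacks the ester, so the glycidate carbon becomes C8 (S) without being touched.

Step 2
Reactants: 2 methyl (2S)-2-hydroxypent-4-ynoate
Product: 3 methyl (2S)-2-[(TBS)oxy]pent-4-ynoate
Conditions: TBSCl, imidazole, DMF, rt
Reagents that add atoms: tert-butyldimethylsilyl chloride (CC(C)(C)[Si](C)(C)Cl)
Why: Standard silylation of a secondary alcohol, which protects C8–OH for the enolate and chromium chemistry that follows.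

Step 3
Reactants: 3 methyl (2S)-2-[(TBS)oxy]pent-4-ynoate
Product: 5 methyl (2S,4E)-2-[(TBS)oxy]-4-methylhepta-4,6-dienoate, via alkenylalane 4 (not isolated)
Conditions: AlMe3, Cp2ZrCl2 (cat.), H2O, CH2Cl2, −25 °C; then CH2=CHBr, Pd(PPh3)4 (cat.), ZnCl2 (cat.), THF, rt
Reagents that add atoms: trimethylaluminium (C[Al](C)C); vinyl bromide (C=CBr)
Why: Zirconium-catalysed syn-methylalumination of the terminal alkyne (Negishi carboalumination) places aluminium on the terminal carbon, and palladium-catalysed coupling with vinyl bromide (Negishi coupling) proceeds with retention, which fixes the E geometry of the future C1=C10 olefin.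

Step 4
Reactants: 6 methyl 3-hydroxypropanoate
Product: 7 methyl 3-[(TBS)oxy]propanoate
Conditions: TBSCl, imidazole, CH2Cl2, rt
Reagents that add atoms: tert-butyldimethylsilyl chloride (CC(C)(C)[Si](C)(C)Cl)
Why: Standard silylation of a primary alcohol, which provides the C11–C12–C13 unit with C13–O protected.

Step 5
Reactants: 5 methyl (2S,4E)-2-[(TBS)oxy]-4-methylhepta-4,6-dienoate; 7 methyl 3-[(TBS)oxy]propanoate
Product: 9 methyl (4S,6E)-4-[(TBS)oxy]-2-{[(TBS)oxy]methyl}-6-methyl-3-oxonona-6,8-dienoate (C2 epimers), via lithium enolate 8 (not isolated)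
Conditions: 7, LDA, THF, −78 °C; then 5, −78 → −40 °C; AcOH
Reagents that add atoms: none
Why: Crossed Claisen condensation: the ester enolate should add to the more electrophilic α-silyloxy ester at low temperature and the product is stored as its chelated enolate, so C8 is not epimerised; the C11 centre is a mixture that step 6 erases.

Step 6
Reactants: 9 methyl (4S,6E)-4-[(TBS)oxy]-2-{[(TBS)oxy]methyl}-6-methyl-3-oxonona-6,8-dienoate
Product: 10 methyl (2Z,4S,6E)-4-[(TBS)oxy]-2-{[(TBS)oxy]methyl}-6-methyl-3-{[(trifluoromethyl)sulfonyl]oxy}nona-2,6,8-trienoate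
Conditions: NaH, Et2O, 0 °C; Tf2O, −20 → 0 °C
Reagents that add atoms: trifluoromethanesulfonic anhydride (O=S(=O)(OS(=O)(=O)C(F)(F)F)C(F)(F)F)
Why: O-sulfonylation of the chelated sodium enolate of the β-keto ester should trap the Z enol triflate (triflate cis to the ester), the geometry that later places C6 cis to C12 for lactonisation.

Step 7
Reactants: 11 ethyl but-2-ynoate
Product: 12 ethyl (2E)-3-(tributylstannyl)but-2-enoate
Conditions: Bu3SnH, LDA, THF, 0 °C; CuBr·SMe2, −78 °C; then 11, MeOH, −78 °C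
Reagents that add atoms: tributyltin hydride (CCCC[SnH](CCCC)CCCC)
Why: syn-Stannylcupration of the ynoate with in situ protonation at −78 °C (kinetic control) should give the E β-stannyl enoate, with tin trans to the carbon that becomes C6; the stannane masks the vinyl iodide during the chromium/nickel step.

Step 8
Reactants: 12 ethyl (2E)-3-(tributylstannyl)but-2-enoate
Product: 13 (2E)-3-(tributylstannyl)but-2-en-1-ol
Conditions: DIBAL-H, CH2Cl2, −78 °C
Reagents that add atoms: none
Why: Hydride reduction of the conjugated ester to the allylic alcohol leaves the vinylstannane and its geometry untouched.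

Step 9
Reactants: 13 (2E)-3-(tributylstannyl)but-2-en-1-ol
Product: 14 (2E)-3-(tributylstannyl)but-2-enal
Conditions: MnO2, CH2Cl2, rt
Reagents that add atoms: none
Why: Selective oxidation of an allylic alcohol on MnO2 under neutral conditions should give the enal without protodestannylation or E/Z isomerisation.

Step 10
Reactants: 10 methyl (2Z,4S,6E)-enol triflate; 14 (2E)-3-(tributylstannyl)but-2-enal
Product: 16 (5R)-4-[(1S,3E)-1-[(TBS)oxy]-3-methylhexa-3,5-dien-1-yl]-3-{[(TBS)oxy]methyl}-5-[(1E)-2-(tributylstannyl)prop-1-en-1-yl]furan-2(5H)-one, via hydroxy ester 15 (not isolated)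
Conditions: CrCl2, NiCl2 (cat.), chiral oxazoline–sulfonamide ligand, Et3N, THF/MeCN, rt
Reagents that add atoms: none
Why: Nozaki–Hiyama–Kishi reaction: the alkenylchromium formed from the triflate with retention adds 1,2 to aldehyde 14, the new alkoxide lies cis to the ester and lactonises to ring B, and the C6 configuration (R by CIP here, 1,3-syn to C8) is imposed by the chiral ligand on chromium (reagent control) while the vinylstannane stays inert.

Step 11
Reactants: 16 stannyl butenolide
Product: 17 (5R)-4-[(1S,3E)-1-[(TBS)oxy]-3-methylhexa-3,5-dien-1-yl]-3-{[(TBS)oxy]methyl}-5-[(1E)-2-iodoprop-1-en-1-yl]furan-2(5H)-one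
Conditions: I2, CH2Cl2, 0 °C
Reagents that add atoms: iodine (II)
Why: Iododestannylation should be much faster than any reaction of iodine with the diene and proceeds with retention, giving the E vinyl iodide with iodine trans to C6.

Step 12
Reactants: 17 iodo diene butenolide
Product: 19 (1(10)E,4E,6R,8S)-8,13-bis[(TBS)oxy]germacra-1(10),4,7(11)-trien-12,6-olide, via alkylborane 18 (not isolated)
Conditions: 9-BBN, THF, 0 °C → rt; then syringe-pump addition to PdCl2(dppf) (cat.), AsPh3, Cs2CO3, DMF/THF/H2O, 45 °C, 1 mM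
Reagents that add atoms: none
Why: 9-BBN should add only to the terminal C2=C3 bond of the diene (boron on C3); zerovalent palladium then inserts into the C4–I bond with retention, the primary alkyl group is transferred from the hydroxyborate to palladium, and reductive elimination forms C3–C4. The closest known reaction type is the B-alkyl Suzuki–Miyaura macrocyclisation used for terpenoid carbocycles. Ring A is closed by intramolecular sp3–sp2 cross-coupling through an eleven-membered palladacycle, and the tether allows no other ring size. No stereocentre is formed: the E geometry of C4=C5 is that of the vinyl iodide and C1=C10 is untouched. The step needs chemoselective hydroboration (terminal vinyl over the trisubstituted, iodo-substituted and butenolide olefins, secured by 9-BBN) and ring closure over oligomerisation (secured by slow addition at 1 mM and by planar ring B, which carries both chains on adjacent carbons). Mild base at 45 °C is chosen so that the acidic C6–H is not epimerised and the germacradiene does not undergo Cope rearrangement.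

Step 13
Reactants: 19 bis-silyl germacratrienolide
Product: 20 (1(10)E,4E,6R,8S)-8,13-dihydroxygermacra-1(10),4,7(11)-trien-12,6-olide
Conditions: TBAF, AcOH, THF, 0 °C → rt
Reagents that add atoms: none
Why: Fluoride should cleave both silyl ethers; acetic acid buffering protects the base-sensitive C6–H, and the C8 alkoxide cannot translactonise because C8 lies trans to C12 across C7=C11.

Step 14
Reactants: 20 diol
Product: 21 (1(10)E,4E,6R,8S)-13-acetoxy-8-hydroxygermacra-1(10),4,7(11)-trien-12,6-olide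
Conditions: AcCl, 2,4,6-collidine, CH2Cl2, −78 °C
Reagents that add atoms: acetyl chloride (CC(Cl)=O)
Why: At −78 °C with a hindered base, the primary C13 hydroxyl should be acetylated selectively over the hindered secondary C8 hydroxyl.

Step 15
Reactants: 21 hydroxy acetate
Product: 22 (1(10)E,4E,6R,8S)-13-acetoxy-8-[(2Z)-2-methylbut-2-enoyloxy]germacra-1(10),4,7(11)-trien-12,6-olide
Conditions: angelic acid, 2,4,6-trichlorobenzoyl chloride, Et3N, toluene, rt; then 21, 75 °C
Reagents that add atoms: angelic acid (C/C=C(/C)C(O)=O)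
Why: Yamaguchi-type esterification with the preformed mixed anhydride and no nucleophilic catalyst should avoid Z→E isomerisation of the angelate, and O-acylation leaves the C8 configuration unchanged.

Step 16
Reactants: 22 angelate acetate
Product: 23 (1R,4R,5R,6S,8S,10R)-13-acetoxy-8-[(2Z)-2-methylbut-2-enoyloxy]-1,10:4,5-diepoxygermacr-7(11)-en-12,6-olide (CNP0251711.2)
Conditions: mCPBA (2.2 equiv), NaHCO3, CH2Cl2, 0 °C
Reagents that add atoms: 3-chloroperoxybenzoic acid (OOC(=O)c1cccc(Cl)c1)
Why: Prilezhaev epoxidation of the two electron-rich trisubstituted ring olefins from the outer face of the crown conformer (both methyls on one face) should give the 1R,10R and 4R,5R epoxides, while the electron-poor butenolide and angelate olefins do not react; the C6 descriptor changes from R to S only because C5 gains priority.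

Compound list
1 | methyl (2S)-oxirane-2-carboxylate | COC(=O)[C@@H]1CO1 | starting material
2 | methyl (2S)-2-hydroxypent-4-ynoate | C#CC[C@H](O)C(=O)OC | intermediate
3 | methyl (2S)-2-[(tert-butyldimethylsilyl)oxy]pent-4-ynoate | C#CC[C@H](O[Si](C)(C)C(C)(C)C)C(=O)OC | intermediate
4 | dimethyl[(1E,4S)-4-[(tert-butyldimethylsilyl)oxy]-5-methoxy-2-methyl-5-oxopent-1-en-1-yl]alumane | C[Al](C)/C=C(\C)C[C@H](O[Si](C)(C)C(C)(C)C)C(=O)OC | intermediate
5 | methyl (2S,4E)-2-[(tert-butyldimethylsilyl)oxy]-4-methylhepta-4,6-dienoate | C=C/C=C(\C)C[C@H](O[Si](C)(C)C(C)(C)C)C(=O)OC | intermediate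
6 | methyl 3-hydroxypropanoate | COC(=O)CCO | starting material
7 | methyl 3-[(tert-butyldimethylsilyl)oxy]propanoate | COC(=O)CCO[Si](C)(C)C(C)(C)C | intermediate
8 | lithium 3-[(tert-butyldimethylsilyl)oxy]-1-methoxyprop-1-en-1-olate | COC(O[Li])=CCO[Si](C)(C)C(C)(C)C | intermediate
9 | methyl (4S,6E)-4-[(tert-butyldimethylsilyl)oxy]-2-{[(tert-butyldimethylsilyl)oxy]methyl}-6-methyl-3-oxonona-6,8-dienoate (C2 epimers) | C=C/C=C(\C)C[C@H](O[Si](C)(C)C(C)(C)C)C(=O)C(CO[Si](C)(C)C(C)(C)C)C(=O)OC | intermediate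
10 | methyl (2Z,4S,6E)-4-[(tert-butyldimethylsilyl)oxy]-2-{[(tert-butyldimethylsilyl)oxy]methyl}-6-methyl-3-{[(trifluoromethyl)sulfonyl]oxy}nona-2,6,8-trienoate | C=C/C=C(\C)C[C@H](O[Si](C)(C)C(C)(C)C)/C(OS(=O)(=O)C(F)(F)F)=C(\CO[Si](C)(C)C(C)(C)C)C(=O)OC | intermediate
11 | ethyl but-2-ynoate | CC#CC(=O)OCC | starting material
12 | ethyl (2E)-3-(tributylstannyl)but-2-enoate | CCCC[Sn](CCCC)(CCCC)/C(C)=C/C(=O)OCC | intermediate
13 | (2E)-3-(tributylstannyl)but-2-en-1-ol | CCCC[Sn](CCCC)(CCCC)/C(C)=C/CO | intermediate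
14 | (2E)-3-(tributylstannyl)but-2-enal | CCCC[Sn](CCCC)(CCCC)/C(C)=C/C=O | intermediate
15 | methyl (2E,4R,5E)-3-[(1S,3E)-1-[(tert-butyldimethylsilyl)oxy]-3-methylhexa-3,5-dien-1-yl]-2-{[(tert-butyldimethylsilyl)oxy]methyl}-4-hydroxy-6-(tributylstannyl)hepta-2,5-dienoate (ester cis to the carbinol carbon) | C=C/C=C(\C)C[C@H](O[Si](C)(C)C(C)(C)C)/C(=C(\CO[Si](C)(C)C(C)(C)C)C(=O)OC)[C@H](O)/C=C(\C)[Sn](CCCC)(CCCC)CCCC | intermediate
16 | (5R)-4-[(1S,3E)-1-[(tert-butyldimethylsilyl)oxy]-3-methylhexa-3,5-dien-1-yl]-3-{[(tert-butyldimethylsilyl)oxy]methyl}-5-[(1E)-2-(tributylstannyl)prop-1-en-1-yl]furan-2(5H)-one | C=C/C=C(\C)C[C@H](O[Si](C)(C)C(C)(C)C)C1=C(CO[Si](C)(C)C(C)(C)C)C(=O)O[C@@H]1/C=C(\C)[Sn](CCCC)(CCCC)CCCC | intermediate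
17 | (5R)-4-[(1S,3E)-1-[(tert-butyldimethylsilyl)oxy]-3-methylhexa-3,5-dien-1-yl]-3-{[(tert-butyldimethylsilyl)oxy]methyl}-5-[(1E)-2-iodoprop-1-en-1-yl]furan-2(5H)-one | C=C/C=C(\C)C[C@H](O[Si](C)(C)C(C)(C)C)C1=C(CO[Si](C)(C)C(C)(C)C)C(=O)O[C@@H]1/C=C(\C)I | intermediate
18 | (5R)-4-[(1S,3E)-6-(9-borabicyclo[3.3.1]nonan-9-yl)-1-[(tert-butyldimethylsilyl)oxy]-3-methylhex-3-en-1-yl]-3-{[(tert-butyldimethylsilyl)oxy]methyl}-5-[(1E)-2-iodoprop-1-en-1-yl]furan-2(5H)-one | B1(C2CCCC1CCC2)CC/C=C(\C)C[C@H](O[Si](C)(C)C(C)(C)C)C1=C(CO[Si](C)(C)C(C)(C)C)C(=O)O[C@@H]1/C=C(\C)I | intermediate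
19 | (1(10)E,4E,6R,8S)-8,13-bis[(tert-butyldimethylsilyl)oxy]germacra-1(10),4,7(11)-trien-12,6-olide | CC(C)(C)[Si](C)(C)O[C@H]1C/C(C)=C/CC/C(C)=C/[C@H]2OC(=O)C(CO[Si](C)(C)C(C)(C)C)=C12 | intermediate
20 | (1(10)E,4E,6R,8S)-8,13-dihydroxygermacra-1(10),4,7(11)-trien-12,6-olide | O[C@H]1C/C(C)=C/CC/C(C)=C/[C@H]2OC(=O)C(CO)=C12 | intermediate
21 | (1(10)E,4E,6R,8S)-13-acetoxy-8-hydroxygermacra-1(10),4,7(11)-trien-12,6-olide | O[C@H]1C/C(C)=C/CC/C(C)=C/[C@H]2OC(=O)C(COC(C)=O)=C12 | intermediate
22 | (1(10)E,4E,6R,8S)-13-acetoxy-8-[(2Z)-2-methylbut-2-enoyloxy]germacra-1(10),4,7(11)-trien-12,6-olide | C/C=C(/C)C(=O)O[C@H]1C/C(C)=C/CC/C(C)=C/[C@H]2OC(=O)C(COC(C)=O)=C12 | intermediate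
23 | (1R,4R,5R,6S,8S,10R)-13-acetoxy-8-[(2Z)-2-methylbut-2-enoyloxy]-1,10:4,5-diepoxygermacr-7(11)-en-12,6-olide (CNP0251711.2) | C/C=C(/C)C(=O)O[C@H]1C[C@@]2(C)O[C@@H]2CC[C@@]2(C)O[C@@H]2[C@H]2OC(=O)C(COC(C)=O)=C12 | target

Total step count: 16
Longest linear sequence: 12 steps (steps 1, 2, 3, 5, 6, 10, 11, 12, 13, 14, 15, 16)

Steps most likely to fail

Step 12 (key step). What may go wrong: oligomerisation outrunning closure of the strained (E,E)-cyclodecadiene, protodeboronation of the alkylborane, or base-induced epimerisation at C6 during the slow addition. Fallback (base-free Negishi ring closure through an alkylzinc instead of the boron route): setting out from 17, hydroboration to 18 followed by oxidation with NaBO3 would give the primary C3 alcohol F1. PPh3/I2/imidazole would convert it into the primary C3 iodide F2. Zinc dust in DMA at 40 °C should insert only into the alkyl C–I bond to give the alkylzinc iodide F3, which Pd(PPh3)4 under high dilution should cyclise to 19, where the route is rejoined.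

Step 10. What may go wrong: poor facial selectivity at C6 (mismatch between the chiral chromium complex and the C8 silyloxy centre) or slow addition of the tetrasubstituted alkenylchromium. Fallback (C–C bond formation separated from stereocontrol, with the carbinol set by reagent-controlled ketone reduction): setting out from 5, Claisen condensation with the lithium enolate F5 of tert-butyl 3-[(tert-butyldimethylsilyl)oxy]propanoate F4 (from commercial tert-butyl 3-hydroxypropanoate and TBSCl) would give the β-keto tert-butyl ester F6. NaH/Tf2O would give the Z enol triflate F7. Ligand-free CrCl2/NiCl2 coupling with 14 would give the hydroxy tert-butyl ester F8 as both C4 epimers, which should not lactonise. Dess–Martin periodinane would give the cross-conjugated dienone F9, and Corey–Bakshi–Shibata reduction the (4R)-hydroxy tert-butyl ester F10. Camphorsulfonic acid would then close the lactone with loss of tert-butanol, coming back to the route at 16.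

Step 16. What may go wrong: attack on the inner face of one olefin if a second ring conformer is populated, or acid-triggered transannular cyclisation of the mono-epoxide. Fallback (reagent control instead of conformational control): setting out from 22, Shi epoxidation with the D-fructose-derived ketone and potassium peroxymonosulfate at buffered pH should impose the R,R sense on both trisubstituted E-olefins and lead directly to 23; no new compound is involved.

Further compounds
F1 | step 12 | (5R)-4-[(1S,3E)-1-[(tert-butyldimethylsilyl)oxy]-6-hydroxy-3-methylhex-3-en-1-yl]-3-{[(tert-butyldimethylsilyl)oxy]methyl}-5-[(1E)-2-iodoprop-1-en-1-yl]furan-2(5H)-one | OCC/C=C(\C)C[C@H](O[Si](C)(C)C(C)(C)C)C1=C(CO[Si](C)(C)C(C)(C)C)C(=O)O[C@@H]1/C=C(\C)I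
F2 | step 12 | (5R)-4-[(1S,3E)-1-[(tert-butyldimethylsilyl)oxy]-6-iodo-3-methylhex-3-en-1-yl]-3-{[(tert-butyldimethylsilyl)oxy]methyl}-5-[(1E)-2-iodoprop-1-en-1-yl]furan-2(5H)-one | ICC/C=C(\C)C[C@H](O[Si](C)(C)C(C)(C)C)C1=C(CO[Si](C)(C)C(C)(C)C)C(=O)O[C@@H]1/C=C(\C)I
F3 | step 12 | alkylzinc iodide derived from F2 (zinc on C3) | I[Zn]CC/C=C(\C)C[C@H](O[Si](C)(C)C(C)(C)C)C1=C(CO[Si](C)(C)C(C)(C)C)C(=O)O[C@@H]1/C=C(\C)I
F4 | step 10 | tert-butyl 3-[(tert-butyldimethylsilyl)oxy]propanoate | CC(C)(C)OC(=O)CCO[Si](C)(C)C(C)(C)C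
F5 | step 10 | lithium 1-tert-butoxy-3-[(tert-butyldimethylsilyl)oxy]prop-1-en-1-olate | CC(C)(C)OC(O[Li])=CCO[Si](C)(C)C(C)(C)C
F6 | step 10 | tert-butyl (4S,6E)-4-[(tert-butyldimethylsilyl)oxy]-2-{[(tert-butyldimethylsilyl)oxy]methyl}-6-methyl-3-oxonona-6,8-dienoate (C2 epimers) | C=C/C=C(\C)C[C@H](O[Si](C)(C)C(C)(C)C)C(=O)C(CO[Si](C)(C)C(C)(C)C)C(=O)OC(C)(C)C
F7 | step 10 | tert-butyl (2Z,4S,6E)-4-[(tert-butyldimethylsilyl)oxy]-2-{[(tert-butyldimethylsilyl)oxy]methyl}-6-methyl-3-{[(trifluoromethyl)sulfonyl]oxy}nona-2,6,8-trienoate | C=C/C=C(\C)C[C@H](O[Si](C)(C)C(C)(C)C)/C(OS(=O)(=O)C(F)(F)F)=C(\CO[Si](C)(C)C(C)(C)C)C(=O)OC(C)(C)C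
F8 | step 10 | tert-butyl (2E,5E)-3-[(1S,3E)-1-[(tert-butyldimethylsilyl)oxy]-3-methylhexa-3,5-dien-1-yl]-2-{[(tert-butyldimethylsilyl)oxy]methyl}-4-hydroxy-6-(tributylstannyl)hepta-2,5-dienoate (C4 epimers) | C=C/C=C(\C)C[C@H](O[Si](C)(C)C(C)(C)C)/C(=C(\CO[Si](C)(C)C(C)(C)C)C(=O)OC(C)(C)C)C(O)/C=C(\C)[Sn](CCCC)(CCCC)CCCC
F9 | step 10 | tert-butyl (2Z,5E)-3-[(1S,3E)-1-[(tert-butyldimethylsilyl)oxy]-3-methylhexa-3,5-dien-1-yl]-2-{[(tert-butyldimethylsilyl)oxy]methyl}-4-oxo-6-(tributylstannyl)hepta-2,5-dienoate | C=C/C=C(\C)C[C@H](O[Si](C)(C)C(C)(C)C)/C(=C(\CO[Si](C)(C)C(C)(C)C)C(=O)OC(C)(C)C)C(=O)/C=C(\C)[Sn](CCCC)(CCCC)CCCC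
F10 | step 10 | tert-butyl (2E,4R,5E)-3-[(1S,3E)-1-[(tert-butyldimethylsilyl)oxy]-3-methylhexa-3,5-dien-1-yl]-2-{[(tert-butyldimethylsilyl)oxy]methyl}-4-hydroxy-6-(tributylstannyl)hepta-2,5-dienoate | C=C/C=C(\C)C[C@H](O[Si](C)(C)C(C)(C)C)/C(=C(\CO[Si](C)(C)C(C)(C)C)C(=O)OC(C)(C)C)[C@H](O)/C=C(\C)[Sn](CCCC)(CCCC)CCCC
F0 | step 16 | none | none
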